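The ratio of target to isomer of the product is the handle you want on this flask, and the south-west run below is that same flask, followed so far.

| flask | starting material | catalyst | remark | time |
|---|---|---|---|---|
| south-west | 0.30 M (fed, over 8.0 s) | 20 mol% | the very flask that is asked about, followed so far; the fed solution adds 0.20 times the starting volume |  |
| west | 0.15 M (fed, over 8.0 s) | 20 mol% | run made earlier; the fed solution adds 0.20 times the starting volume |  |
| flask | 0.30 M (fed, over 8.0 s) | 20 mol% | the fed solution adds 0.20 times the starting volume | 30 min |

| run | time / min | starting material / % | target / % | isomer of the product / % |
|---|---|---|---|---|
| south-west | 0.167 | 29.0 | 20.3 | 5.2 |
| south-west | 0.500 | 5.7 | 39.7 | 10.6 |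
| south-west | 0.833 | 1.7 | 43.8 | 11.9 |
| south-west | 1.33 | 0.4 | 44.7 | 11.5 |
| south-west | 2.00 | 0 | 45.8 | 12.5 |
| south-west | 2.50 | 0 | 45.3 | 12.3 |
| west | 0.833 | 5.7 | 35.9 | 9.7 |
| west | 2.50 | 0.4 | 42.7 | 12.2 |
| west | 4.00 | 0 | 42.9 | 11.5 |
| west | 6.00 | 0.5 | 42.8 | 11.7 |
| west | 10.0 | 0 | 43.6 | 11.8 |
| west | 12.0 | 0 | 43.2 | 11.7 |

(each reading ± 0.3 percentage points)

1. why nothing more happens at 30 min, or that something still does (other conformer counts as not reacted) (no working catalyst is left / all of the starting material has reacted / forward and back rates have come level / it is still moving)
2. part of the starting material that has turned into other species by 30 min (other conformer does not count)
3. how much target there is at 30 min, in percent of the starting material charged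
4. how much isomer of the product there is at 30 min, in percent of the starting material charged

- percent here means starting material units held: one self-condensation product counts as two
- amounts are per litre of the starting volume; all of the dose is in the solution fed
- steps thought possible: starting material <-> other conformer; starting material + catalyst -> catalyst + target; catalyst + other conformer -> catalyst + isomer of the product; 2 starting material -> self-condensation product
- in a conversion other conformer counts as not yet reacted
- the reaction counts as stopped when no species that holds the starting material changes by six tenths of a point or more over the second half of the time
- a reading of starting material is of its free form alone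

Read the south-west table column against column. Starting material falls to 0 % by 2.00 min, and from there target and isomer of the product stand flat within the scatter of 0.3 percentage points, with target over isomer of the product at 3.67 on the last two rows. Call this split, target made per isomer of the product made, the selectivity factor. The south-west run already reads 3.75 at 0.500 min, and the west run, at half the [starting material], reads 3.69 on its last two rows. Both steps run on [catalyst], so it cancels in the ratio, and what remains, beside the two rate constants, is [starting material] over [other conformer], which the steady split of these two runs says is held steady while they last.

Now write the balance of the catalyst, charged in the smaller amount: of the steps thought possible, none removes it, so I expect no halt from that side. In the flat rows of the south-west run starting material reads 0 %, and with isomer of the product flat there I take other conformer to have drained with it. The missing 42.0 % I book as self-condensation product. My own reckoning for this flask at 30 min is therefore the mean of those rows, 45.5 % of target and 12.4 % of isomer of the product.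

The forecast, level with me on target and a shade lower on isomer of the product, gives 45.5 % and 12.3 % at 100 % conversion, with the verdict "all of the starting material has reacted", on the grounds that “Nothing is left to react”.

At 30 min this flask gives 45.4 % of target and 12.2 % of isomer of the product at 100 % conversion, and its verdict is "all of the starting material has reacted".

    starting material ⇌ other conformer (K = 0.570, k = 1.50 s⁻¹)
    starting material + catalyst → catalyst + target (k = 1.50 L mol⁻¹ s⁻¹)
    catalyst + other conformer → catalyst + isomer of the product (k = 0.720 L mol⁻¹ s⁻¹)
    2 starting material → self-condensation product (k = 0.680 L mol⁻¹ s⁻¹)

Your reading of 3.67 shares the 57.6 % that this flask holds as target and isomer of the product together into 45.3 % and 12.3 %. In the run with the back reaction taken away, isomer of the product reads 93.3 % against 12.2 % in this flask, because other conformer returns to starting material here. In the neighbour flask with 1.2 M of starting material, self-condensation product stands at 32.3 %, so the selectivity factor shares out the rest as 53.2 % of target and 14.5 % of isomer of the product; computed, that neighbour flask gives 53.9 % and 13.9 %.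

(Readings and results are simulated on assumed constants; noise was put on by code.)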